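**Retrosynthetic overview**
- The target is cut at the CH2–C(=O) bond on the cyclopentane side: a neopentyl-type organolithium (cyclopentane fragment A) adds to a chromene-acetaldehyde (fragment B); both ketones are unveiled together in the last step.
- Fragment A comes from 2-[(1S,2S)-2-formyl-1,2-dimethylcyclopentyl]acetic acid, made by ozonolysis of an enol silane obtained by enantioselective deprotonation of meso cis-1,5-dimethylbicyclo[3.3.0]octan-3-one.
- That bicycle comes from the Weiss–Cook condensation of biacetyl with dimethyl 3-oxoglutarate: the first cyclopentane closes by intramolecular aldol addition, the second by intramolecular Michael addition, fixing the cis vicinal quaternary methyls; one ring stays as the target's cyclopentane, the other is cut open.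
- Fragment B comes from a Pd-catalysed aryl C–O closure of a (Z)-2-bromostyryl tertiary alcohol, itself from Sonogashira coupling and Lindlar reduction of an (R)-tertiary propargylic alcohol (Sharpless epoxidation, epoxy-chloride fragmentation).
- Ring order: carbocycle (step 1), then the pyran ring of the chromene (step 20), then fragment union; no ring is formed after the union.

Assumption: the (R,R)-lithium amide in step 5 is taken to give enol silane 11 as drawn (sense by analogy with other cis-fused bicyclo[3.3.0]octan-3-ones); if it gives the antipode, the (S,S)-amide is used instead.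

**Fragment A (steps 1–10)**

Step 1
Reactants: 1 butane-2,3-dione (biacetyl); 2 dimethyl 3-oxopentanedioate (2 equiv)
Product: 5 tetramethyl cis-3,7-dihydroxy-1,5-dimethylbicyclo[3.3.0]octa-2,6-diene-2,4,6,8-tetracarboxylate, via cyclopentenone 3 (not isolated), via Michael acceptor 4 (not isolated)
Conditions: aq. NaHCO3 buffer (pH 8.3), rt, 24 h; product filtered off
Reagents that add atoms: none
Why: Weiss–Cook condensation in which the first cyclopentane closes by intramolecular aldol addition (3) and, after conjugate addition of the second ketodiester and loss of water (4), the second closes by intramolecular Michael addition, the bicyclo[3.3.0] frame allowing only the cis fusion so that the two quaternary methyl carbons are set cis.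

Step 2
Reactants: 5 tetramethyl cis-3,7-dihydroxy-1,5-dimethylbicyclo[3.3.0]octa-2,6-diene-2,4,6,8-tetracarboxylate
Product: 6 cis-1,5-dimethylbicyclo[3.3.0]octane-3,7-dione (meso)
Conditions: 1 M HCl, AcOH, reflux
Reagents that add atoms: none
Why: acidic ester hydrolysis followed by fourfold β-keto acid decarboxylation, which cannot touch the quaternary ring-fusion carbons.

Step 3
Reactants: 6 cis-1,5-dimethylbicyclo[3.3.0]octane-3,7-dione
Product: 7 7,7-(ethylenedioxy)-cis-1,5-dimethylbicyclo[3.3.0]octan-3-one (mono-dioxolane, meso)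
Conditions: HOCH2CH2OH (1.0 equiv), TsOH·H2O (cat.), benzene, reflux (Dean–Stark); dione and bis-ketal recycled
Reagents that add atoms: ethylene glycol, OCCO
Why: acid-catalysed ketalisation with one equivalent of diol gives the separable mono-ketal statistically and so tells the two equivalent ketones apart.

Step 4
Reactants: 7 7,7-(ethylenedioxy)-cis-1,5-dimethylbicyclo[3.3.0]octan-3-one
Product: 10 cis-1,5-dimethylbicyclo[3.3.0]octan-3-one (meso), via hydrazone 8 (not isolated), via deoxygenated ketal 9 (not isolated)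
Conditions: N2H4·H2O, KOH, diethylene glycol, 130 → 200 °C; then 2 M HCl, THF, rt
Reagents that add atoms: water, O
Why: Wolff–Kishner (Huang-Minlon) reduction removes the free carbonyl through its hydrazone while the base-stable dioxolane survives and is then hydrolysed by acid to the ketone.

Step 5
Reactants: 10 cis-1,5-dimethylbicyclo[3.3.0]octan-3-one
Product: 11 (1R,5S)-1,5-dimethyl-3-(trimethylsilyloxy)bicyclo[3.3.0]oct-2-ene
Conditions: (R,R)-bis(1-phenylethyl)amine, n-BuLi, LiCl, THF, −78 °C; then Me3SiCl and 10 (in situ quench), −100 °C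
Reagents that add atoms: chlorotrimethylsilane, C[Si](C)(C)Cl
Why: enantioselective deprotonation with a chiral lithium amide (Koga–Simpkins desymmetrisation) removes one of the two enantiotopic α-CH2 protons of the meso ketone and thereby fixes the absolute configuration of both quaternary carbons at once.

Step 6
Reactants: 11 (1R,5S)-1,5-dimethyl-3-(trimethylsilyloxy)bicyclo[3.3.0]oct-2-ene
Product: 12 2-[(1S,2S)-2-formyl-1,2-dimethylcyclopentyl]acetic acid
Conditions: O3, CH2Cl2–MeOH, −78 °C; Me2S, −78 °C → rt; aqueous work-up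
Reagents that add atoms: ozone, [O-][O+]=O
Why: ozonolysis of the silyl enol ether cleaves the enol C=C to an aldehyde on one quaternary carbon and, after loss of the silyl group, a CH2CO2H arm on the other, without touching either stereocentre.

Step 7
Reactants: 13 2-methylbut-3-yn-2-ol
Product: 14 triethyl[(2-methylbut-3-yn-2-yl)oxy]silane
Conditions: Et3SiCl, imidazole, DMF, rt
Reagents that add atoms: chlorotriethylsilane, CC[Si](CC)(CC)Cl
Why: imidazole-promoted silylation protects the tertiary propargylic alcohol for the organolithium steps.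

Step 8
Reactants: 12 2-[(1S,2S)-2-formyl-1,2-dimethylcyclopentyl]acetic acid; 14 triethyl[(2-methylbut-3-yn-2-yl)oxy]silane
Product: 18 2-[(1S,2S)-2-{1-[(tert-butyldimethylsilyl)oxy]-4-methyl-4-[(triethylsilyl)oxy]pent-2-yn-1-yl}-1,2-dimethylcyclopentyl]acetic acid (both carbinol epimers), via lithium acetylide 15 (not isolated), via carboxylate alkoxide 16 (not isolated), via silyl ester 17 (not isolated)
Conditions: 12, NaH, THF, 0 °C; 14, n-BuLi, THF, −78 °C, then added to the carboxylate at −78 °C; t-BuMe2SiOTf, −78 → 0 °C; K2CO3, MeOH–H2O work-up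
Reagents that add atoms: tert-butyldimethylsilyl trifluoromethanesulfonate, CC(C)(C)[Si](C)(C)OS(=O)(=O)C(F)(F)F
Why: acetylide 1,2-addition to the non-enolisable neopentyl aldehyde of the preformed carboxylate, with in situ O-silylation to stop lactonisation and mild basic work-up to cleave only the silyl ester; the new carbinol centre forms as a mixture that is erased by the oxidation in step 25.

Step 9
Reactants: 18 the alkynyl acid from step 8
Product: 19 2-[(1S,2S)-2-{(2Z)-1-[(tert-butyldimethylsilyl)oxy]-4-methyl-4-[(triethylsilyl)oxy]pent-2-en-1-yl}-1,2-dimethylcyclopentyl]acetic acid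
Conditions: H2 (1 atm), Pd/CaCO3 poisoned with Pb(OAc)2 (Lindlar catalyst), quinoline, EtOAc, rt
Reagents that add atoms: none
Why: Lindlar semihydrogenation delivers both hydrogens to the same face of the alkyne and stops at the Z-alkene.

Step 10
Reactants: 19 the (Z)-alkenyl acid from step 9
Product: 21 tert-butyl{[(2Z)-1-[(1S,2R)-2-(iodomethyl)-1,2-dimethylcyclopentyl]-4-methyl-4-(triethylsilyloxy)pent-2-en-1-yl]oxy}dimethylsilane, via Barton ester 20 (not isolated)
Conditions: N-hydroxypyridine-2-thione, DCC, DMAP (cat.), CH2Cl2, 0 °C → rt, dark; then CHI3, benzene, hν (tungsten lamp), rt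
Reagents that add atoms: iodoform, IC(I)I
Why: Barton decarboxylative iodination, in which the primary radical released from the thiohydroxamate ester abstracts iodine from CHI3 faster than it can cyclise onto the alkene, giving the neopentyl iodide without any substitution at the hindered carbon (the CIP label of that carbon changes to R only because CH2I now outranks the ring carbon).

**Fragment B (steps 11–22)**

Step 11
Reactants: 22 but-3-yn-1-ol
Product: 23 (but-3-yn-1-yloxy)(tert-butyl)dimethylsilane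
Conditions: t-BuMe2SiCl, imidazole, DMF, rt
Reagents that add atoms: tert-butylchlorodimethylsilane, CC(C)(C)[Si](C)(C)Cl
Why: standard silyl protection of the primary alcohol before the organoaluminium chemistry.

Step 12
Reactants: 23 (but-3-yn-1-yloxy)(tert-butyl)dimethylsilane
Product: 25 (2E)-5-[(tert-butyldimethylsilyl)oxy]-3-methylpent-2-en-1-ol, via alkenylalane 24 (not isolated)
Conditions: Me3Al (2.5 equiv), Cp2ZrCl2 (0.25 equiv), CH2Cl2, 0 °C → rt; then (CH2O)n, 0 °C → rt; aq. potassium sodium tartrate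
Reagents that add atoms: trimethylaluminium, C[Al](C)C; formaldehyde (from paraformaldehyde), C=O
Why: Negishi zirconium-catalysed carboalumination adds CH3 and Al syn across the terminal alkyne and the alkenylalane is hydroxymethylated with retention, giving the trisubstituted E-allylic alcohol.

Step 13
Reactants: 25 (2E)-5-[(tert-butyldimethylsilyl)oxy]-3-methylpent-2-en-1-ol
Product: 26 [(2R,3R)-3-{2-[(tert-butyldimethylsilyl)oxy]ethyl}-3-methyloxiran-2-yl]methanol
Conditions: Ti(OiPr)4 (10 mol%), D-(−)-diethyl tartrate (12 mol%), t-BuOOH, 4 Å MS, CH2Cl2, −20 °C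
Reagents that add atoms: tert-butyl hydroperoxide, CC(C)(C)OO
Why: Katsuki–Sharpless asymmetric epoxidation, in which the D-(−)-tartrate–titanium complex delivers oxygen to the face that gives the (2R,3R)-epoxide (mirror image of the geraniol/L-(+)-tartrate outcome) and so sets the carbon that becomes C2 of the chromene.

Step 14
Reactants: 26 the (2R,3R)-epoxy alcohol
Product: 27 tert-butyl{2-[(2R,3S)-3-(chloromethyl)-2-methyloxiran-2-yl]ethoxy}dimethylsilane
Conditions: PPh3, CCl4, NaHCO3, reflux
Reagents that add atoms: tetrachloromethane, ClC(Cl)(Cl)Cl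
Why: Appel chlorination of the primary alcohol under neutral conditions leaves the epoxide and both stereocentres untouched (the CH descriptor changes only because CH2Cl outranks the ring carbon).

Step 15
Reactants: 27 the epoxy chloride
Product: 29 (3R)-5-[(tert-butyldimethylsilyl)oxy]-3-methylpent-1-yn-3-ol, via chlorovinyl alkoxide 28 (not isolated)
Conditions: n-BuLi (3.2 equiv), THF, −78 → −30 °C; aq. NH4Cl
Reagents that add atoms: none
Why: base-induced fragmentation of a 2,3-epoxy chloride (deprotonation next to chlorine opens the epoxide to a chlorovinyl alkoxide, then loss of HCl gives the alkyne), in which the C–O bond of the tertiary carbon is never broken, so its configuration is retained.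

Step 16
Reactants: 30 4-methoxy-2-methylaniline
Product: 31 2-iodo-4-methoxy-6-methylaniline
Conditions: I2, NaHCO3, CH2Cl2–H2O, rt
Reagents that add atoms: iodine, II
Why: electrophilic aromatic iodination goes to the only free position ortho to the strongly directing amino group, the para position being blocked.

Step 17
Reactants: 31 2-iodo-4-methoxy-6-methylaniline
Product: 33 2-bromo-1-iodo-5-methoxy-3-methylbenzene, via diazonium bromide 32 (not isolated)
Conditions: NaNO2, 48% aq. HBr, 0 °C; then CuBr, HBr, 70 °C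
Reagents that add atoms: hydrogen bromide, Br
Why: Sandmeyer reaction replaces the diazotised amino group by bromine, putting the bromide between the methyl group and the iodide.

Step 18
Reactants: 29 (3R)-5-[(tert-butyldimethylsilyl)oxy]-3-methylpent-1-yn-3-ol; 33 2-bromo-1-iodo-5-methoxy-3-methylbenzene
Product: 34 (3R)-1-(2-bromo-5-methoxy-3-methylphenyl)-5-[(tert-butyldimethylsilyl)oxy]-3-methylpent-1-yn-3-ol
Conditions: PdCl2(PPh3)2 (2 mol%), CuI (copper monoiodide, 4 mol%), Et3N, THF, rt
Reagents that add atoms: none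
Why: Sonogashira coupling is chemoselective for the C–I bond over the more hindered C–Br bond and tolerates the free tertiary alcohol.

Step 19
Reactants: 34 the aryl alkyne
Product: 35 (1Z,3R)-1-(2-bromo-5-methoxy-3-methylphenyl)-5-[(tert-butyldimethylsilyl)oxy]-3-methylpent-1-en-3-ol
Conditions: H2 (1 atm), Pd/CaCO3 poisoned with Pb(OAc)2 (Lindlar catalyst), quinoline, EtOAc, rt
Reagents that add atoms: none
Why: Lindlar semihydrogenation gives the Z-styrene by syn addition of hydrogen and leaves the aryl bromide intact.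

Step 20
Reactants: 35 the (Z)-bromostyryl tertiary alcohol
Product: 36 tert-butyl{2-[(2R)-6-methoxy-2,8-dimethyl-2H-chromen-2-yl]ethoxy}dimethylsilane
Conditions: Pd(OAc)2 (5 mol%), 2-(di-tert-butylphosphino)-1,1'-binaphthyl (6 mol%), Cs2CO3, toluene, 80 °C
Reagents that add atoms: none
Why: Buchwald-type palladium-catalysed intramolecular C–O coupling of the aryl bromide with the tertiary alkoxide (no β-hydrogen on the carbinol carbon) closes the pyran ring with retention, because the bond from oxygen to the stereocentre is not broken and the Z-alkene holds the two ends together.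

Step 21
Reactants: 36 the chromene silyl ether
Product: 37 2-[(2R)-6-methoxy-2,8-dimethyl-2H-chromen-2-yl]ethan-1-ol
Conditions: Bu4NF, THF, 0 °C → rt
Reagents that add atoms: none
Why: fluoride-mediated desilylation frees the primary alcohol without affecting the chromene.

Step 22
Reactants: 37 2-[(2R)-6-methoxy-2,8-dimethyl-2H-chromen-2-yl]ethan-1-ol
Product: 38 2-[(2R)-6-methoxy-2,8-dimethyl-2H-chromen-2-yl]acetaldehyde
Conditions: Dess–Martin periodinane, NaHCO3, CH2Cl2, 0 °C; used at once
Reagents that add atoms: none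
Why: Dess–Martin oxidation under buffered, non-basic conditions gives the β-aryloxy aldehyde without E1cB opening of the pyran ring.

**Union and end-game (steps 23–25)**

Step 23
Reactants: 21 the neopentyl iodide from step 10; 38 2-[(2R)-6-methoxy-2,8-dimethyl-2H-chromen-2-yl]acetaldehyde
Product: 40 (3Z)-5-[(tert-butyldimethylsilyl)oxy]-5-[(1S,2S)-2-{2-hydroxy-3-[(2R)-6-methoxy-2,8-dimethyl-2H-chromen-2-yl]propyl}-1,2-dimethylcyclopentyl]-2-methyl-2-(triethylsilyloxy)pent-3-ene (carbinol epimers), via alkyllithium 39 (not isolated)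
Conditions: 21, t-BuLi (2.1 equiv), Et2O–pentane, −78 °C; then 38, Et2O, −78 °C; aq. NH4Cl
Reagents that add atoms: none
Why: iodine–lithium exchange gives the neopentyl-type alkyllithium, which at −78 °C adds to the aldehyde carbonyl faster than it enolises it; the new carbinol centre is erased in step 25.

Step 24
Reactants: 40 the bis-silyl ether from step 23
Product: 41 (3Z)-1-[(1S,2S)-2-{2-hydroxy-3-[(2R)-6-methoxy-2,8-dimethyl-2H-chromen-2-yl]propyl}-1,2-dimethylcyclopentyl]-4-methylpent-2-ene-1,4-diol (carbinol epimers)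
Conditions: Bu4NF (3 equiv), THF, rt → 40 °C
Reagents that add atoms: none
Why: fluoride cleaves both silyl ethers while no ketone is yet present, so no base-sensitive β-aryloxy ketone or Z-enone is exposed to the basic reagent.

Step 25
Reactants: 41 the triol from step 24
Product: 42 (2Z)-4-hydroxy-1-[(1S,2S)-2-{3-[(2R)-6-methoxy-2,8-dimethyl-2H-chromen-2-yl]-2-oxopropyl}-1,2-dimethylcyclopentyl]-4-methylpent-2-en-1-one (target)
Conditions: Dess–Martin periodinane (3 equiv), NaHCO3, CH2Cl2, 0 °C → rt
Reagents that add atoms: none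
Why: Dess–Martin oxidation converts both secondary alcohols (the tertiary one is inert) into the β-aryloxy ketone and the Z-enone under buffered conditions that neither isomerise the alkene nor open the chromene.

Any minor enantiomer of either fragment ends as a diastereomer of 42 and is removed by chromatography at that stage.

**Compound list**
1 | butane-2,3-dione (biacetyl) | CC(=O)C(C)=O | starting material
2 | dimethyl 3-oxopentanedioate | COC(=O)CC(=O)CC(=O)OC | starting material
3 | dimethyl 5-hydroxy-4,5-dimethyl-2-oxocyclopent-3-ene-1,3-dicarboxylate (stereoisomer mixture) | COC(=O)C1C(=O)C(C(=O)OC)=C(C)C1(C)O | intermediate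
4 | cyclopentenone of 3 carrying the second ketodiester unit C-bonded at C4, after loss of the C5 hydroxyl as water (stereoisomer mixture) | COC(=O)CC(=O)C(C(=O)OC)C1(C)C(C)=C(C(=O)OC)C(=O)C1C(=O)OC | intermediate
5 | tetramethyl cis-3,7-dihydroxy-1,5-dimethylbicyclo[3.3.0]octa-2,6-diene-2,4,6,8-tetracarboxylate | COC(=O)C1=C(O)C(C(=O)OC)[C@@]2(C)C(C(=O)OC)=C(O)C(C(=O)OC)[C@@]12C | intermediate
6 | cis-1,5-dimethylbicyclo[3.3.0]octane-3,7-dione (meso) | C[C@]12CC(=O)C[C@@]1(C)CC(=O)C2 | intermediate
7 | 7,7-(ethylenedioxy)-cis-1,5-dimethylbicyclo[3.3.0]octan-3-one (meso) | C[C@]12CC(=O)C[C@@]1(C)CC3(OCCO3)C2 | intermediate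
8 | hydrazone of 7 | C[C@]12CC(=NN)C[C@@]1(C)CC3(OCCO3)C2 | intermediate
9 | 3,3-(ethylenedioxy)-cis-1,5-dimethylbicyclo[3.3.0]octane | C[C@]12CCC[C@@]1(C)CC3(OCCO3)C2 | intermediate
10 | cis-1,5-dimethylbicyclo[3.3.0]octan-3-one (meso) | C[C@]12CCC[C@@]1(C)CC(=O)C2 | intermediate
11 | (1R,5S)-1,5-dimethyl-3-(trimethylsilyloxy)bicyclo[3.3.0]oct-2-ene | C[Si](C)(C)OC1=C[C@@]2(C)CCC[C@@]2(C)C1 | intermediate
12 | 2-[(1S,2S)-2-formyl-1,2-dimethylcyclopentyl]acetic acid | OC(=O)C[C@]1(C)CCC[C@]1(C)C=O | intermediate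
13 | 2-methylbut-3-yn-2-ol | CC(C)(O)C#C | starting material
14 | triethyl[(2-methylbut-3-yn-2-yl)oxy]silane | C#CC(C)(C)O[Si](CC)(CC)CC | intermediate
15 | lithium acetylide of 14 | [Li]C#CC(C)(C)O[Si](CC)(CC)CC | intermediate
16 | sodium carboxylate lithium alkoxide adduct of 12 and 15 (carbinol epimers) | [Na+].[Li+].[O-]C(=O)C[C@]1(C)CCC[C@]1(C)C([O-])C#CC(C)(C)O[Si](CC)(CC)CC | intermediate
17 | tert-butyldimethylsilyl ester of 18 | CC(C)(C)[Si](C)(C)OC(=O)C[C@]1(C)CCC[C@]1(C)C(O[Si](C)(C)C(C)(C)C)C#CC(C)(C)O[Si](CC)(CC)CC | intermediate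
18 | 2-[(1S,2S)-2-{1-[(tert-butyldimethylsilyl)oxy]-4-methyl-4-[(triethylsilyl)oxy]pent-2-yn-1-yl}-1,2-dimethylcyclopentyl]acetic acid (carbinol epimers) | OC(=O)C[C@]1(C)CCC[C@]1(C)C(O[Si](C)(C)C(C)(C)C)C#CC(C)(C)O[Si](CC)(CC)CC | intermediate
19 | 2-[(1S,2S)-2-{(2Z)-1-[(tert-butyldimethylsilyl)oxy]-4-methyl-4-[(triethylsilyl)oxy]pent-2-en-1-yl}-1,2-dimethylcyclopentyl]acetic acid (carbinol epimers) | OC(=O)C[C@]1(C)CCC[C@]1(C)C(O[Si](C)(C)C(C)(C)C)/C=C\C(C)(C)O[Si](CC)(CC)CC | intermediate
20 | Barton ester of 19 (O-acyl derivative of N-hydroxypyridine-2-thione) | S=C1C=CC=CN1OC(=O)C[C@]1(C)CCC[C@]1(C)C(O[Si](C)(C)C(C)(C)C)/C=C\C(C)(C)O[Si](CC)(CC)CC | intermediate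
21 | tert-butyl{[(2Z)-1-[(1S,2R)-2-(iodomethyl)-1,2-dimethylcyclopentyl]-4-methyl-4-(triethylsilyloxy)pent-2-en-1-yl]oxy}dimethylsilane (carbinol epimers) | IC[C@]1(C)CCC[C@]1(C)C(O[Si](C)(C)C(C)(C)C)/C=C\C(C)(C)O[Si](CC)(CC)CC | intermediate
22 | but-3-yn-1-ol | C#CCCO | starting material
23 | (but-3-yn-1-yloxy)(tert-butyl)dimethylsilane | C#CCCO[Si](C)(C)C(C)(C)C | intermediate
24 | (E)-[4-(tert-butyldimethylsilyloxy)-2-methylbut-1-en-1-yl]dimethylalane | C[Al](C)/C=C(\C)CCO[Si](C)(C)C(C)(C)C | intermediate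
25 | (2E)-5-[(tert-butyldimethylsilyl)oxy]-3-methylpent-2-en-1-ol | OC/C=C(\C)CCO[Si](C)(C)C(C)(C)C | intermediate
26 | [(2R,3R)-3-{2-[(tert-butyldimethylsilyl)oxy]ethyl}-3-methyloxiran-2-yl]methanol | OC[C@H]1O[C@]1(C)CCO[Si](C)(C)C(C)(C)C | intermediate
27 | tert-butyl{2-[(2R,3S)-3-(chloromethyl)-2-methyloxiran-2-yl]ethoxy}dimethylsilane | ClC[C@H]1O[C@]1(C)CCO[Si](C)(C)C(C)(C)C | intermediate
28 | lithium (3R)-5-[(tert-butyldimethylsilyl)oxy]-1-chloro-3-methylpent-1-en-3-olate | ClC=C[C@@](C)(CCO[Si](C)(C)C(C)(C)C)O[Li] | intermediate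
29 | (3R)-5-[(tert-butyldimethylsilyl)oxy]-3-methylpent-1-yn-3-ol | C#C[C@@](C)(CCO[Si](C)(C)C(C)(C)C)O | intermediate
30 | 4-methoxy-2-methylaniline | COc1ccc(N)c(C)c1 | starting material
31 | 2-iodo-4-methoxy-6-methylaniline | COc1cc(C)c(N)c(I)c1 | intermediate
32 | 2-iodo-4-methoxy-6-methylbenzenediazonium bromide | COc1cc(C)c([N+]#N)c(I)c1.[Br-] | intermediate
33 | 2-bromo-1-iodo-5-methoxy-3-methylbenzene | COc1cc(C)c(Br)c(I)c1 | intermediate
34 | (3R)-1-(2-bromo-5-methoxy-3-methylphenyl)-5-[(tert-butyldimethylsilyl)oxy]-3-methylpent-1-yn-3-ol | COc1cc(C)c(Br)c(C#C[C@@](C)(CCO[Si](C)(C)C(C)(C)C)O)c1 | intermediate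
35 | (1Z,3R)-1-(2-bromo-5-methoxy-3-methylphenyl)-5-[(tert-butyldimethylsilyl)oxy]-3-methylpent-1-en-3-ol | COc1cc(C)c(Br)c(/C=C\[C@@](C)(CCO[Si](C)(C)C(C)(C)C)O)c1 | intermediate
36 | tert-butyl{2-[(2R)-6-methoxy-2,8-dimethyl-2H-chromen-2-yl]ethoxy}dimethylsilane | COc1cc(C)c2c(c1)C=C[C@@](C)(CCO[Si](C)(C)C(C)(C)C)O2 | intermediate
37 | 2-[(2R)-6-methoxy-2,8-dimethyl-2H-chromen-2-yl]ethan-1-ol | COc1cc(C)c2c(c1)C=C[C@@](C)(CCO)O2 | intermediate
38 | 2-[(2R)-6-methoxy-2,8-dimethyl-2H-chromen-2-yl]acetaldehyde | COc1cc(C)c2c(c1)C=C[C@@](C)(CC=O)O2 | intermediate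
39 | alkyllithium from 21 (Li in place of I) | [Li]C[C@]1(C)CCC[C@]1(C)C(O[Si](C)(C)C(C)(C)C)/C=C\C(C)(C)O[Si](CC)(CC)CC | intermediate
40 | secondary alcohol from 39 and 38, both silyl ethers in place (carbinol epimers) | COc1cc(C)c2c(c1)C=C[C@@](C)(CC(O)C[C@]1(C)CCC[C@]1(C)C(O[Si](C)(C)C(C)(C)C)/C=C\C(C)(C)O[Si](CC)(CC)CC)O2 | intermediate
41 | (3Z)-1-[(1S,2S)-2-{2-hydroxy-3-[(2R)-6-methoxy-2,8-dimethyl-2H-chromen-2-yl]propyl}-1,2-dimethylcyclopentyl]-4-methylpent-2-ene-1,4-diol (carbinol epimers) | COc1cc(C)c2c(c1)C=C[C@@](C)(CC(O)C[C@]1(C)CCC[C@]1(C)C(O)/C=C\C(C)(C)O)O2 | intermediate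
42 | (2Z)-4-hydroxy-1-[(1S,2S)-2-{3-[(2R)-6-methoxy-2,8-dimethyl-2H-chromen-2-yl]-2-oxopropyl}-1,2-dimethylcyclopentyl]-4-methylpent-2-en-1-one | COc1cc(C)c2c(c1)C=C[C@@](C)(CC(=O)C[C@]1(C)CCC[C@]1(C)C(=O)/C=C\C(C)(C)O)O2 | target

**Step count**
Total: 25 steps. Longest linear sequence: 13 steps (11, 12, 13, 14, 15, 18, 19, 20, 21, 22, 23, 24, 25), which is 0.52 of the total. The cyclopentane branch is 12 steps (1–6, 8–10, 23–25); the side branches are step 7 and steps 16–17.

**Steps most likely to fail, with fallbacks**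

Step 5 (enantioselective deprotonation). The ee and the sense of induction on this particular meso ketone are untested. The fallback replaces the chiral base by organocatalytic desymmetrisation and sets out from 10. Proline-catalysed α-aminoxylation with nitrosobenzene (DMSO, rt; proline enantiomer chosen so that the CH2 next to the (R)-bridgehead reacts) gives (1S,5S)-2-(anilinooxy)-1,5-dimethylbicyclo[3.3.0]octan-3-one F1. N–O cleavage with CuSO4 in MeOH gives (1S,5S)-2-hydroxy-1,5-dimethylbicyclo[3.3.0]octan-3-one F2. NaIO4 in aqueous THF then cleaves the acyloin to the aldehyde-acid, and the route is rejoined at 12.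

Step 20 (palladium-catalysed C–O ring closure). The aryl bromide is electron-rich and flanked on both sides, and the tertiary alkoxide is hindered. The fallback builds the chromene by a phenol–enal annulation and separates the enantiomers; it sets out from 25. MnO2 in CH2Cl2 gives (2E)-5-[(tert-butyldimethylsilyl)oxy]-3-methylpent-2-enal F3. Condensation with commercial 4-methoxy-2-methylphenol (PhB(OH)2, propionic acid, toluene, reflux; ortho-quinone methide formation and oxa-6π electrocyclisation) gives racemic tert-butyl[2-(6-methoxy-2,8-dimethyl-2H-chromen-2-yl)ethoxy]dimethylsilane F4. Bu4NF gives racemic 2-(6-methoxy-2,8-dimethyl-2H-chromen-2-yl)ethan-1-ol F5. Preparative chiral SFC (cellulose tris(3,5-dimethylphenylcarbamate) phase) then delivers the (R)-enantiomer, and the route is rejoined at 37.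

Step 23 (alkyllithium addition to the β-aryloxy aldehyde). The risks are enolisation with ring opening of 38 and silyl migration in 39. The fallback replaces carbonyl addition by a palladium-catalysed acyl cross-coupling; it sets out from 21 and 38. Pinnick oxidation of 38 (NaClO2, NaH2PO4, 2-methylbut-2-ene, t-BuOH–H2O) gives 2-[(2R)-6-methoxy-2,8-dimethyl-2H-chromen-2-yl]acetic acid F6. EtSH, DCC and DMAP give S-ethyl 2-[(2R)-6-methoxy-2,8-dimethyl-2H-chromen-2-yl]ethanethioate F7. Zinc insertion into 21 (Zn dust, LiCl, THF, 40 °C) gives the alkylzinc iodide F8. Fukuyama coupling of F7 with F8 (PdCl2(PPh3)2, toluene–THF, rt) gives the bis-silyl ether of the central ketone F9. HF·pyridine in THF–pyridine gives the dihydroxy ketone F10. Dess–Martin oxidation of its allylic alcohol then gives the target, and the route is rejoined at 42.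

**Further compounds**
F1 | step 5 | (1S,5S)-2-(anilinooxy)-1,5-dimethylbicyclo[3.3.0]octan-3-one | O=C1C(ONc3ccccc3)[C@@]2(C)CCC[C@@]2(C)C1
F2 | step 5 | (1S,5S)-2-hydroxy-1,5-dimethylbicyclo[3.3.0]octan-3-one | O=C1C(O)[C@@]2(C)CCC[C@@]2(C)C1
F3 | step 20 | (2E)-5-[(tert-butyldimethylsilyl)oxy]-3-methylpent-2-enal | O=C/C=C(\C)CCO[Si](C)(C)C(C)(C)C
F4 | step 20 | racemic tert-butyl[2-(6-methoxy-2,8-dimethyl-2H-chromen-2-yl)ethoxy]dimethylsilane | COc1cc(C)c2c(c1)C=CC(C)(CCO[Si](C)(C)C(C)(C)C)O2
F5 | step 20 | racemic 2-(6-methoxy-2,8-dimethyl-2H-chromen-2-yl)ethan-1-ol | COc1cc(C)c2c(c1)C=CC(C)(CCO)O2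
F6 | step 23 | 2-[(2R)-6-methoxy-2,8-dimethyl-2H-chromen-2-yl]acetic acid | COc1cc(C)c2c(c1)C=C[C@@](C)(CC(=O)O)O2
F7 | step 23 | S-ethyl 2-[(2R)-6-methoxy-2,8-dimethyl-2H-chromen-2-yl]ethanethioate | COc1cc(C)c2c(c1)C=C[C@@](C)(CC(=O)SCC)O2
F8 | step 23 | alkylzinc iodide from 21 (ZnI in place of I) | I[Zn]C[C@]1(C)CCC[C@]1(C)C(O[Si](C)(C)C(C)(C)C)/C=C\C(C)(C)O[Si](CC)(CC)CC
F9 | step 23 | bis-silyl ether of the central ketone (42 with the enone carbonyl as CH–OSi(t-Bu)Me2 and the tertiary OH as OSiEt3) | COc1cc(C)c2c(c1)C=C[C@@](C)(CC(=O)C[C@]1(C)CCC[C@]1(C)C(O[Si](C)(C)C(C)(C)C)/C=C\C(C)(C)O[Si](CC)(CC)CC)O2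
F10 | step 23 | dihydroxy ketone (42 with the enone carbonyl as CH–OH) | COc1cc(C)c2c(c1)C=C[C@@](C)(CC(=O)C[C@]1(C)CCC[C@]1(C)C(O)/C=C\C(C)(C)O)O2
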